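## Retrosynthetic overview
1. Variabilin ⇒ its 4-O-methyl ether ⇒ (E1cB dehydration) β-hydroxy lactone ⇒ intermolecular γ-aldol between C5-lithiated 4-methoxy-3-methylfuran-2(5H)-one and an (S)-α-methyl C20 furyl dienal. This is the key C–C bond.
2. Dienal ⇒ E,E-allylic bromide (furan + C10 unit) + an (S)-silyloxy sulfone made from (R)-Roche ester and methyl phenyl sulfone (alkylation, then desulfonylation). The only stereocentre is bought.
3. Allylic bromide ⇒ furan-3-ylmethyl Grignard reagent + a C10 allylic chloride made from geranyl acetate by E-selective SeO2 oxidation.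
4. Rings: the furan is bought intact (furan-3-ylmethanol). The butenolide ring is closed first and separately from ethyl 2-methylacetoacetate (bromination, lactonisation), before the fragments are joined. No ring is formed afterwards.

Assumption: n-BuLi, LDA, TBAF and Li2CuCl4 are bought as solutions; stereocentres that are erased later (C4 of 23, the two new centres of 33 and 34) are carried as mixtures and drawn without configuration.

## Route

**Step 1**
Reactants: 1 geranyl acetate [(2E)-3,7-dimethylocta-2,6-dien-1-yl acetate]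
Product: 2 (2E,6E)-8-hydroxy-3,7-dimethylocta-2,6-dien-1-yl acetate
Conditions: SeO2 (0.1 equiv), salicylic acid (0.1 equiv), t-BuOOH (3 equiv), CH2Cl2, 0 °C → rt, 24 h; chromatography
Reagents that add atoms: tert-butyl hydroperoxide CC(C)(C)OO (net source of the new O; SeO2 O=[Se]=O is the catalytic carrier)
Why: The SeO2-catalysed allylic oxidation (ene reaction, then [2,3]-sigmatropic shift) attacks the electron-rich distal alkene at its E-methyl group, so the new allylic alcohol is E and the acetate-deactivated 2,3-alkene is untouched.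

**Step 2**
Reactants: 2 (2E,6E)-8-hydroxy-3,7-dimethylocta-2,6-dien-1-yl acetate
Product: 3 (2E,6E)-8-[(tert-butyldimethylsilyl)oxy]-3,7-dimethylocta-2,6-dien-1-yl acetate
Conditions: TBSCl, imidazole, CH2Cl2, rt
Reagents that add atoms: tert-butyldimethylsilyl chloride CC(C)(C)[Si](C)(C)Cl
Why: Imidazole-promoted O-silylation of a primary alcohol masks the C8 oxygen against the later Grignard reagent.

**Step 3**
Reactants: 3 (2E,6E)-8-[(tert-butyldimethylsilyl)oxy]-3,7-dimethylocta-2,6-dien-1-yl acetate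
Product: 4 (2E,6E)-8-[(tert-butyldimethylsilyl)oxy]-3,7-dimethylocta-2,6-dien-1-ol
Conditions: K2CO3 (0.2 equiv), MeOH, rt
Reagents that add atoms: none
Why: Base-catalysed transesterification removes the acetate, and the TBS ether is stable to carbonate in methanol.

**Step 4**
Reactants: 4 (2E,6E)-8-[(tert-butyldimethylsilyl)oxy]-3,7-dimethylocta-2,6-dien-1-ol
Product: 6 tert-butyl{[(2E,6E)-8-chloro-2,6-dimethylocta-2,6-dien-1-yl]oxy}dimethylsilane, via allylic mesylate 5 (not isolated)
Conditions: MsCl, LiCl, 2,4,6-collidine, DMF, 0 °C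
Reagents that add atoms: lithium chloride [Li+].[Cl-]; methanesulfonyl chloride CS(=O)(=O)Cl (stays only in 5)
Why: In the Collington–Meyers chlorination, chloride displaces the mesylate formed in situ by SN2 at the primary carbon, without allylic transposition or E/Z loss.

**Step 5**
Reactants: 7 furan-3-ylmethanol
Product: 9 3-(chloromethyl)furan, via furan-3-ylmethyl mesylate 8 (not isolated)
Conditions: MsCl, LiCl, 2,4,6-collidine, DMF, 0 °C; pentane extraction, careful concentration, use at once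
Reagents that add atoms: lithium chloride [Li+].[Cl-]; methanesulfonyl chloride CS(=O)(=O)Cl (stays only in 8)
Why: The same acid-free mesylation/SN2 chloride displacement (Collington–Meyers) spares the acid-sensitive furan.

**Step 6**
Reactants: 9 3-(chloromethyl)furan (2 equiv); 6 tert-butyl{[(2E,6E)-8-chloro-2,6-dimethylocta-2,6-dien-1-yl]oxy}dimethylsilane
Product: 11 tert-butyl{[(2E,6E)-9-(furan-3-yl)-2,6-dimethylnona-2,6-dien-1-yl]oxy}dimethylsilane, via furan-3-ylmethylmagnesium chloride 10 (not isolated)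
Conditions: Mg (activated, excess), THF, 0 °C, slow addition of 9; then cannulate into 6, Li2CuCl4 (5 mol %), THF, 0 °C → rt
Reagents that add atoms: magnesium [Mg] (stays only in 10)
Why: The Kochi-type copper-catalysed Grignard cross-coupling substitutes the primary, γ,γ-disubstituted allylic chloride at the α-carbon (SN2), keeps the E-alkene, and bonds through the CH2 of the furylmethyl unit.

**Step 7**
Reactants: 11 tert-butyl{[(2E,6E)-9-(furan-3-yl)-2,6-dimethylnona-2,6-dien-1-yl]oxy}dimethylsilane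
Product: 12 (2E,6E)-9-(furan-3-yl)-2,6-dimethylnona-2,6-dien-1-ol
Conditions: TBAF, THF, rt
Reagents that add atoms: none
Why: Fluoride-induced desilylation is neutral to the furan and to both alkenes.

**Step 8**
Reactants: 12 (2E,6E)-9-(furan-3-yl)-2,6-dimethylnona-2,6-dien-1-ol
Product: 14 3-[(3E,7E)-9-bromo-4,8-dimethylnona-3,7-dien-1-yl]furan, via allylic mesylate 13 (not isolated)
Conditions: MsCl, Et3N, THF, −45 °C; then LiBr, THF, 0 °C; quick cold work-up, used crude
Reagents that add atoms: lithium bromide [Li+].[Br-]; methanesulfonyl chloride CS(=O)(=O)Cl (stays only in 13)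
Why: Mesylation followed by SN2 bromide displacement gives the primary allylic bromide under acid-free conditions, with the alkene geometry retained.

**Step 9**
Reactants: 15 methyl (R)-3-hydroxy-2-methylpropanoate [(R)-Roche ester]
Product: 16 methyl (R)-3-[(tert-butyldimethylsilyl)oxy]-2-methylpropanoate
Conditions: TBSCl, imidazole, CH2Cl2, 0 °C → rt
Reagents that add atoms: tert-butyldimethylsilyl chloride CC(C)(C)[Si](C)(C)Cl
Why: This simple O-silylation does not touch the chiral-pool stereocentre, which becomes C18 of the target.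

**Step 10**
Reactants: 16 methyl (R)-3-[(tert-butyldimethylsilyl)oxy]-2-methylpropanoate
Product: 17 (S)-3-[(tert-butyldimethylsilyl)oxy]-2-methylpropan-1-ol
Conditions: DIBAL-H (2.5 equiv), CH2Cl2, −78 → 0 °C; Rochelle salt work-up
Reagents that add atoms: none
Why: The hydride reduction goes straight through to the alcohol so no enolisable aldehyde builds up, and the descriptor changes only through CIP priorities.

**Step 11**
Reactants: 17 (S)-3-[(tert-butyldimethylsilyl)oxy]-2-methylpropan-1-ol
Product: 18 (R)-tert-butyl(3-iodo-2-methylpropoxy)dimethylsilane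
Conditions: I2, PPh3, imidazole, CH2Cl2, 0 °C
Reagents that add atoms: iodine II
Why: The Appel-type (Garegg–Samuelsson) iodination acts at the CH2OH carbon only and is too mild for the silyl migration that would racemise the compound.

**Step 12**
Reactants: 19 methyl phenyl sulfone (2 equiv); 18 (R)-tert-butyl(3-iodo-2-methylpropoxy)dimethylsilane
Product: 21 (S)-tert-butyldimethyl[2-methyl-4-(phenylsulfonyl)butoxy]silane, via lithiomethyl phenyl sulfone 20 (not isolated)
Conditions: n-BuLi, THF–DMPU, −78 °C; then 18, −78 °C → rt, 12 h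
Reagents that add atoms: n-butyllithium [Li]CCCC (Li stays only in 20)
Why: SN2 alkylation of the sulfone-stabilised carbanion with a primary iodide adds one carbon, and excess sulfone suppresses double alkylation.

**Step 13**
Reactants: 21 (S)-tert-butyldimethyl[2-methyl-4-(phenylsulfonyl)butoxy]silane; 14 3-[(3E,7E)-9-bromo-4,8-dimethylnona-3,7-dien-1-yl]furan
Product: 23 tert-butyl{[(2S,6E,10E)-13-(furan-3-yl)-2,6,10-trimethyl-4-(phenylsulfonyl)trideca-6,10-dien-1-yl]oxy}dimethylsilane (C4 epimers), via α-lithio sulfone 22 (not isolated)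
Conditions: n-BuLi (1.05 equiv), THF, −78 °C, 30 min; then 14, −78 → −20 °C
Reagents that add atoms: n-butyllithium [Li]CCCC (Li stays only in 22)
Why: The soft lithiated sulfone allylates by SN2 at the primary carbon of 14, and the new sulfonyl-bearing centre is irrelevant because step 14 removes it.

**Step 14**
Reactants: 23 tert-butyl{[(2S,6E,10E)-13-(furan-3-yl)-2,6,10-trimethyl-4-(phenylsulfonyl)trideca-6,10-dien-1-yl]oxy}dimethylsilane
Product: 24 tert-butyl{[(2S,6E,10E)-13-(furan-3-yl)-2,6,10-trimethyltrideca-6,10-dien-1-yl]oxy}dimethylsilane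
Conditions: 6% Na(Hg), Na2HPO4, MeOH–THF, −20 °C → rt
Reagents that add atoms: none
Why: Reductive desulfonylation by single-electron transfer cleaves the alkyl C–S bond, and because the sulfone is not allylic neither alkene can migrate or isomerise.

**Step 15**
Reactants: 24 tert-butyl{[(2S,6E,10E)-13-(furan-3-yl)-2,6,10-trimethyltrideca-6,10-dien-1-yl]oxy}dimethylsilane
Product: 25 (2S,6E,10E)-13-(furan-3-yl)-2,6,10-trimethyltrideca-6,10-dien-1-ol
Conditions: TBAF, THF, rt
Reagents that add atoms: none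
Why: Fluoride-induced desilylation frees the primary alcohol without affecting any other group.

**Step 16**
Reactants: 25 (2S,6E,10E)-13-(furan-3-yl)-2,6,10-trimethyltrideca-6,10-dien-1-ol
Product: 26 (2S,6E,10E)-13-(furan-3-yl)-2,6,10-trimethyltrideca-6,10-dienal
Conditions: Dess–Martin periodinane, NaHCO3, CH2Cl2, 0 °C → rt; used the same day
Reagents that add atoms: none
Why: The buffered Dess–Martin oxidation stops at the aldehyde under near-neutral conditions, so the α-stereocentre, the furan and the alkenes survive.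

**Step 17**
Reactants: 27 ethyl 2-methylacetoacetate (ethyl 2-methyl-3-oxobutanoate)
Product: 29 ethyl 4-bromo-2-methyl-3-oxobutanoate, via ethyl 2-bromo-2-methyl-3-oxobutanoate 28 (not isolated)
Conditions: Br2 (1.0 equiv), CHCl3, 0 °C → rt, 16 h (HBr kept in the flask); purge, concentrate
Reagents that add atoms: bromine BrBr
Why: Electrophilic α-bromination is followed by the HBr-catalysed α→γ bromine migration, which gives the more stable primary bromoketone.

**Step 18**
Reactants: 29 ethyl 4-bromo-2-methyl-3-oxobutanoate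
Product: 30 4-hydroxy-3-methylfuran-2(5H)-one (3-methyltetronic acid)
Conditions: neat, 48% aq HBr (drops), 100–110 °C, 8 h; trituration and crystallisation
Reagents that add atoms: none
Why: In this thermal lactonisation the ester carbonyl oxygen displaces the primary bromide (5-exo-tet) and bromide then removes the ethyl group, closing the butenolide ring as its stable enol.

**Step 19**
Reactants: 30 4-hydroxy-3-methylfuran-2(5H)-one
Product: 31 4-methoxy-3-methylfuran-2(5H)-one
Conditions: Me2SO4, K2CO3, acetone, reflux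
Reagents that add atoms: dimethyl sulfate COS(=O)(=O)OC
Why: O-alkylation of the vinylogous acid with a hard methylating agent gives mainly the conjugated 4-methoxy isomer, which is purified by chromatography.

**Step 20 (key step)**
Reactants: 31 4-methoxy-3-methylfuran-2(5H)-one (1.5 equiv); 26 (2S,6E,10E)-13-(furan-3-yl)-2,6,10-trimethyltrideca-6,10-dienal
Product: 33 5-[(2S,6E,10E)-13-(furan-3-yl)-1-hydroxy-2,6,10-trimethyltrideca-6,10-dien-1-yl]-4-methoxy-3-methylfuran-2(5H)-one (diastereomer mixture), via lithium furanolate 32 (not isolated)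
Conditions: LDA (1.45 equiv), THF, −78 °C, 40 min; then 26, −78 °C, 1 h; AcOH/THF quench at −78 °C
Reagents that add atoms: lithium diisopropylamide [Li+].CC(C)[N-]C(C)C (Li stays only in 32)
Why: In this intermolecular vinylogous aldol addition the aromatic 2-furanolate reacts at C5 faster than it enolises the aldehyde at −78 °C, so the (S)-centre is kept, and the two new centres need no control because step 21 destroys them.

**Step 21**
Reactants: 33 5-[(2S,6E,10E)-13-(furan-3-yl)-1-hydroxy-2,6,10-trimethyltrideca-6,10-dien-1-yl]-4-methoxy-3-methylfuran-2(5H)-one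
Product: 35 (5Z)-5-[(2S,6E,10E)-13-(furan-3-yl)-2,6,10-trimethyltrideca-6,10-dien-1-ylidene]-4-methoxy-3-methylfuran-2(5H)-one, via secondary mesylate 34 (not isolated)
Conditions: MsCl, Et3N, CH2Cl2, 0 °C; then DBU, 0 °C → rt, 1–2 h; chromatography
Reagents that add atoms: methanesulfonyl chloride CS(=O)(=O)Cl (stays only in 34)
Why: Mesylation and E1cB elimination through the C5 furanolate converge both diastereomers on the Z-alkene, which avoids the clash between the side chain and the 4-OMe group, while the non-acidic C–H at the (S)-centre is not touched.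

**Step 22**
Reactants: 35 (5Z)-5-[(2S,6E,10E)-13-(furan-3-yl)-2,6,10-trimethyltrideca-6,10-dien-1-ylidene]-4-methoxy-3-methylfuran-2(5H)-one
Product: 37 (18S)-variabilin [(5Z)-5-[(2S,6E,10E)-13-(furan-3-yl)-2,6,10-trimethyltrideca-6,10-dien-1-ylidene]-4-hydroxy-3-methylfuran-2(5H)-one], via lithium tetronate 36 (not isolated)
Conditions: n-PrSLi (4 equiv, from n-PrSH + n-BuLi), HMPA, rt, 2 h, Ar; then cold 1 M HCl to pH 3, Et2O extraction
Reagents that add atoms: lithium propane-1-thiolate [Li+].CCC[S-] (Li stays only in 36)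
Why: SN2 O-demethylation of the vinylogous methyl ester by a soft thiolate irreversibly releases the stabilised tetronate anion at room temperature, without the acid that would damage the furan and the alkenes.

## Compound list
1 | geranyl acetate | CC(=O)OC/C=C(C)/CCC=C(C)C | starting material
2 | (2E,6E)-8-hydroxy-3,7-dimethylocta-2,6-dien-1-yl acetate | CC(=O)OC/C=C(C)/CC/C=C(C)/CO | intermediate
3 | (2E,6E)-8-[(tert-butyldimethylsilyl)oxy]-3,7-dimethylocta-2,6-dien-1-yl acetate | CC(=O)OC/C=C(C)/CC/C=C(C)/CO[Si](C)(C)C(C)(C)C | intermediate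
4 | (2E,6E)-8-[(tert-butyldimethylsilyl)oxy]-3,7-dimethylocta-2,6-dien-1-ol | OC/C=C(C)/CC/C=C(C)/CO[Si](C)(C)C(C)(C)C | intermediate
5 | (2E,6E)-8-[(tert-butyldimethylsilyl)oxy]-3,7-dimethylocta-2,6-dien-1-yl methanesulfonate | CS(=O)(=O)OC/C=C(C)/CC/C=C(C)/CO[Si](C)(C)C(C)(C)C | intermediate
6 | tert-butyl{[(2E,6E)-8-chloro-2,6-dimethylocta-2,6-dien-1-yl]oxy}dimethylsilane | ClC/C=C(C)/CC/C=C(C)/CO[Si](C)(C)C(C)(C)C | intermediate
7 | furan-3-ylmethanol | OCc1ccoc1 | starting material
8 | furan-3-ylmethyl methanesulfonate | CS(=O)(=O)OCc1ccoc1 | intermediate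
9 | 3-(chloromethyl)furan | ClCc1ccoc1 | intermediate
10 | (furan-3-ylmethyl)magnesium chloride | Cl[Mg]Cc1ccoc1 | intermediate
11 | tert-butyl{[(2E,6E)-9-(furan-3-yl)-2,6-dimethylnona-2,6-dien-1-yl]oxy}dimethylsilane | CC(C)(C)[Si](C)(C)OC/C(C)=C/CC/C(C)=C/CCc1ccoc1 | intermediate
12 | (2E,6E)-9-(furan-3-yl)-2,6-dimethylnona-2,6-dien-1-ol | OC/C(C)=C/CC/C(C)=C/CCc1ccoc1 | intermediate
13 | (2E,6E)-9-(furan-3-yl)-2,6-dimethylnona-2,6-dien-1-yl methanesulfonate | CS(=O)(=O)OC/C(C)=C/CC/C(C)=C/CCc1ccoc1 | intermediate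
14 | 3-[(3E,7E)-9-bromo-4,8-dimethylnona-3,7-dien-1-yl]furan | BrC/C(C)=C/CC/C(C)=C/CCc1ccoc1 | intermediate
15 | methyl (R)-3-hydroxy-2-methylpropanoate | COC(=O)[C@H](C)CO | starting material
16 | methyl (R)-3-[(tert-butyldimethylsilyl)oxy]-2-methylpropanoate | COC(=O)[C@H](C)CO[Si](C)(C)C(C)(C)C | intermediate
17 | (S)-3-[(tert-butyldimethylsilyl)oxy]-2-methylpropan-1-ol | OC[C@H](C)CO[Si](C)(C)C(C)(C)C | intermediate
18 | (R)-tert-butyl(3-iodo-2-methylpropoxy)dimethylsilane | IC[C@H](C)CO[Si](C)(C)C(C)(C)C | intermediate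
19 | methyl phenyl sulfone | CS(=O)(=O)c1ccccc1 | starting material
20 | [(phenylsulfonyl)methyl]lithium | [Li]CS(=O)(=O)c1ccccc1 | intermediate
21 | (S)-tert-butyldimethyl[2-methyl-4-(phenylsulfonyl)butoxy]silane | O=S(=O)(CC[C@H](C)CO[Si](C)(C)C(C)(C)C)c1ccccc1 | intermediate
22 | α-lithio derivative of 21 | [Li]C(C[C@H](C)CO[Si](C)(C)C(C)(C)C)S(=O)(=O)c1ccccc1 | intermediate
23 | tert-butyl{[(2S,6E,10E)-13-(furan-3-yl)-2,6,10-trimethyl-4-(phenylsulfonyl)trideca-6,10-dien-1-yl]oxy}dimethylsilane (C4 epimers) | CC(C)(C)[Si](C)(C)OC[C@@H](C)CC(C/C(C)=C/CC/C(C)=C/CCc1ccoc1)S(=O)(=O)c1ccccc1 | intermediate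
24 | tert-butyl{[(2S,6E,10E)-13-(furan-3-yl)-2,6,10-trimethyltrideca-6,10-dien-1-yl]oxy}dimethylsilane | CC(C)(C)[Si](C)(C)OC[C@@H](C)CCC/C(C)=C/CC/C(C)=C/CCc1ccoc1 | intermediate
25 | (2S,6E,10E)-13-(furan-3-yl)-2,6,10-trimethyltrideca-6,10-dien-1-ol | OC[C@@H](C)CCC/C(C)=C/CC/C(C)=C/CCc1ccoc1 | intermediate
26 | (2S,6E,10E)-13-(furan-3-yl)-2,6,10-trimethyltrideca-6,10-dienal | O=C[C@@H](C)CCC/C(C)=C/CC/C(C)=C/CCc1ccoc1 | intermediate
27 | ethyl 2-methyl-3-oxobutanoate | CCOC(=O)C(C)C(C)=O | starting material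
28 | ethyl 2-bromo-2-methyl-3-oxobutanoate | CCOC(=O)C(C)(Br)C(C)=O | intermediate
29 | ethyl 4-bromo-2-methyl-3-oxobutanoate | CCOC(=O)C(C)C(=O)CBr | intermediate
30 | 4-hydroxy-3-methylfuran-2(5H)-one | CC1=C(O)COC1=O | intermediate
31 | 4-methoxy-3-methylfuran-2(5H)-one | COC1=C(C)C(=O)OC1 | intermediate
32 | lithium 4-methoxy-3-methylfuran-2-olate | [Li+].COc1coc([O-])c1C | intermediate
33 | 5-[(2S,6E,10E)-13-(furan-3-yl)-1-hydroxy-2,6,10-trimethyltrideca-6,10-dien-1-yl]-4-methoxy-3-methylfuran-2(5H)-one (diastereomer mixture) | COC1=C(C)C(=O)OC1C(O)[C@@H](C)CCC/C(C)=C/CC/C(C)=C/CCc2ccoc2 | intermediate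
34 | methanesulfonate of 33 | COC1=C(C)C(=O)OC1C(OS(C)(=O)=O)[C@@H](C)CCC/C(C)=C/CC/C(C)=C/CCc2ccoc2 | intermediate
35 | (5Z)-5-[(2S,6E,10E)-13-(furan-3-yl)-2,6,10-trimethyltrideca-6,10-dien-1-ylidene]-4-methoxy-3-methylfuran-2(5H)-one | CC1=C(OC)/C(=C/[C@@H](C)CCC/C(C)=C/CC/C(C)=C/CCc2ccoc2)OC1=O | intermediate
36 | lithium salt of variabilin | [Li+].CC1=C([O-])/C(=C/[C@@H](C)CCC/C(C)=C/CC/C(C)=C/CCc2ccoc2)OC1=O | intermediate
37 | (18S)-variabilin | CC1=C(O)/C(=C/[C@@H](C)CCC/C(C)=C/CC/C(C)=C/CCc2ccoc2)OC1=O | target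

## Totals
Total step count: 22.
Longest linear sequence: 14 steps (1, 2, 3, 4, 6, 7, 8, 13, 14, 15, 16, 20, 21, 22).

## Three steps most likely to fail

**Step 6 (furylmethyl Grignard formation and Cu-catalysed coupling).** The risks are Wurtz dimerisation during Mg insertion, attack through C2 of the furan, and SN2′ substitution.

The fallback reverses the polarity. It sets out from 6 (with 9) and comes back at 11.
- Chloride 6 is heated with PhSO2Na in DMF to give the allylic sulfone tert-butyl{[(2E,6E)-2,6-dimethyl-8-(phenylsulfonyl)octa-2,6-dien-1-yl]oxy}dimethylsilane F1.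
- n-BuLi in THF at −78 °C converts F1 into its α-lithio derivative F2.
- F2 is alkylated by 3-(chloromethyl)furan 9 to give tert-butyl{[(2E,6E)-9-(furan-3-yl)-2,6-dimethyl-8-(phenylsulfonyl)nona-2,6-dien-1-yl]oxy}dimethylsilane F3.
- Palladium-catalysed hydride desulfonylation (PdCl2(dppp), LiBHEt3, THF, 0 °C) then removes the sulfonyl group without moving or isomerising the alkene and delivers 11.

**Step 20 (lithium furanolate aldol).** The risks are enolisation or epimerisation of the α-branched aldehyde by the basic nucleophile, and retro-aldol on work-up.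

The fallback uses a neutral silyl nucleophile. It sets out from 31 (with 26) and comes back at 35, bypassing 33 and 34.
- 31 is treated with TBSOTf and i-Pr2NEt in CH2Cl2 at 0 °C to give the silyloxyfuran tert-butyl[(4-methoxy-3-methylfuran-2-yl)oxy]dimethylsilane F4.
- F4 adds to 26 in the same flask under TBSOTf catalysis (vinylogous Mukaiyama aldol). The product is the silyl-protected adduct 5-{(2S,6E,10E)-1-[(tert-butyldimethylsilyl)oxy]-13-(furan-3-yl)-2,6,10-trimethyltrideca-6,10-dien-1-yl}-4-methoxy-3-methylfuran-2(5H)-one F5.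
- Added DBU eliminates silanol by E1cB and gives 35.

**Step 22 (thiolate demethylation).** The risks are reversible thiolate addition to the dienyl lactone, slow cleavage, and loss of the air-sensitive product.

The fallback changes the O-protecting group to one removed by fluoride. It sets out from 30 (with 26) and comes back at 37.
- Mitsunobu alkylation of 30 (2-(trimethylsilyl)ethanol, PPh3, DIAD, THF) gives 3-methyl-4-[2-(trimethylsilyl)ethoxy]furan-2(5H)-one F6.
- LDA at −78 °C gives its lithium furanolate F7, which adds to 26 to give the aldol adduct F8.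
- MsCl/Et3N gives the mesylate F9, and DBU gives the (Z)-ylidene 2-(trimethylsilyl)ethyl tetronate F10.
- TBAF in THF at 0 °C fragments the silylethyl group to the tetrabutylammonium salt of variabilin F11.
- Acidification to pH 3 gives 37.

## Further compounds
F1 | step 6 | tert-butyl{[(2E,6E)-2,6-dimethyl-8-(phenylsulfonyl)octa-2,6-dien-1-yl]oxy}dimethylsilane | CC(C)(C)[Si](C)(C)OC/C(C)=C/CC/C(C)=C/CS(=O)(=O)c1ccccc1
F2 | step 6 | α-lithio derivative of F1 | [Li]C(/C=C(C)/CC/C=C(C)/CO[Si](C)(C)C(C)(C)C)S(=O)(=O)c1ccccc1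
F3 | step 6 | tert-butyl{[(2E,6E)-9-(furan-3-yl)-2,6-dimethyl-8-(phenylsulfonyl)nona-2,6-dien-1-yl]oxy}dimethylsilane | CC(C)(C)[Si](C)(C)OC/C(C)=C/CC/C(C)=C/C(Cc1ccoc1)S(=O)(=O)c1ccccc1
F4 | step 20 | tert-butyl[(4-methoxy-3-methylfuran-2-yl)oxy]dimethylsilane | COc1coc(O[Si](C)(C)C(C)(C)C)c1C
F5 | step 20 | 5-{(2S,6E,10E)-1-[(tert-butyldimethylsilyl)oxy]-13-(furan-3-yl)-2,6,10-trimethyltrideca-6,10-dien-1-yl}-4-methoxy-3-methylfuran-2(5H)-one | COC1=C(C)C(=O)OC1C(O[Si](C)(C)C(C)(C)C)[C@@H](C)CCC/C(C)=C/CC/C(C)=C/CCc2ccoc2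
F6 | step 22 | 3-methyl-4-[2-(trimethylsilyl)ethoxy]furan-2(5H)-one | CC1=C(OCC[Si](C)(C)C)COC1=O
F7 | step 22 | lithium 3-methyl-4-[2-(trimethylsilyl)ethoxy]furan-2-olate | [Li+].[O-]c1occ(OCC[Si](C)(C)C)c1C
F8 | step 22 | 5-[(2S,6E,10E)-13-(furan-3-yl)-1-hydroxy-2,6,10-trimethyltrideca-6,10-dien-1-yl]-3-methyl-4-[2-(trimethylsilyl)ethoxy]furan-2(5H)-one | CC1=C(OCC[Si](C)(C)C)C(OC1=O)C(O)[C@@H](C)CCC/C(C)=C/CC/C(C)=C/CCc2ccoc2
F9 | step 22 | methanesulfonate of F8 | CC1=C(OCC[Si](C)(C)C)C(OC1=O)C(OS(C)(=O)=O)[C@@H](C)CCC/C(C)=C/CC/C(C)=C/CCc2ccoc2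
F10 | step 22 | (5Z)-5-[(2S,6E,10E)-13-(furan-3-yl)-2,6,10-trimethyltrideca-6,10-dien-1-ylidene]-3-methyl-4-[2-(trimethylsilyl)ethoxy]furan-2(5H)-one | CC1=C(OCC[Si](C)(C)C)/C(=C/[C@@H](C)CCC/C(C)=C/CC/C(C)=C/CCc2ccoc2)OC1=O
F11 | step 22 | tetrabutylammonium salt of variabilin | CCCC[N+](CCCC)(CCCC)CCCC.CC1=C([O-])/C(=C/[C@@H](C)CCC/C(C)=C/CC/C(C)=C/CCc2ccoc2)OC1=O
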